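## Retrosynthetic overview

1. Ring A, the benzoyl ring (C1 carries the depside carbonyl, C2 an OH, C4 an oxygen, C6 the CH3), has oxygen on alternate carbons like a folded tetraketide. Its C1–C6 bond is therefore cut by a retro-aldol to an open 3,5,7-trioxooctanoyl chain that already sits on the 4-O of ring B, the methyl orsellinate ring.
2. Two decorations of ring A are removed first: the C3–Cl (chlorination directed by the neighbouring 2-OH) and the 4-O–CH3 (methylation of the only unchelated phenol). This leads back to methyl lecanorate.
3. The aryl triketo ester comes from an acylketene and the free 4-OH of methyl orsellinate. The ketene comes from a diketo-dioxinone, made from 2,2,6-trimethyl-dioxinone by two acetylations: acetyl chloride on the dienolate, then an acetyl Weinreb amide on the dianion.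
4. Ring order: ring B is purchased, the dioxinone ring is sacrificial, and ring A is the only ring formed (step 4).

Key step: step 4

Assumption: the target has no stereocentre, and compounds 4, 8 and 11 are drawn as keto tautomers although they exist as keto–enol mixtures.

## Route

Step 1
Reactants: 1 2,2,6-trimethyl-4H-1,3-dioxin-4-one; 2 acetyl chloride
Product: 4 2,2-dimethyl-6-(2-oxopropyl)-4H-1,3-dioxin-4-one, via lithium dienolate 3 (not isolated)
Conditions: 1 (2.0 equiv), LiHMDS (1 M in THF, 2.1 equiv), THF, −78 °C; then 2 (1.0 equiv), −78 → −20 °C; 1 M HCl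
Reagents that add atoms: none
Why: This is a γ-selective C-acylation (crossed Claisen-type condensation) of the extended lithium dienolate of a 6-methyl-dioxinone with an acid chloride, and the second equivalent of enolate takes up the more acidic proton of 4 so that no second acylation should follow.

Step 2
Reactants: 4 2,2-dimethyl-6-(2-oxopropyl)-4H-1,3-dioxin-4-one; 5 N-methoxy-N-methylacetamide
Product: 8 6-(2,4-dioxopentyl)-2,2-dimethyl-4H-1,3-dioxin-4-one, via dilithium dianion 6 (not isolated), via tetrahedral adduct 7 (not isolated)
Conditions: LDA (commercial 2 M solution, 2.2 equiv), THF, −78 → −40 °C; then 5 (1.1 equiv), −78 → −10 °C; cold 1 M HCl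
Reagents that add atoms: none
Why: This is a dianion Claisen acylation of the β-dicarbonyl type, in which the terminal CH2 carbanion formed last is the more nucleophilic site, and a Weinreb amide replaces a second charge of acetyl chloride because its chelated adduct 7 holds until the acid quench and so prevents O-acylation, double addition and proton transfer from the very acidic product.

Step 3
Reactants: 8 6-(2,4-dioxopentyl)-2,2-dimethyl-4H-1,3-dioxin-4-one; 9 methyl orsellinate (methyl 2,4-dihydroxy-6-methylbenzoate)
Product: 11 methyl 2-hydroxy-6-methyl-4-[(3,5,7-trioxooctanoyl)oxy]benzoate, via acylketene 10 (not isolated)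
Conditions: 9 (2 equiv), PhMe (0.3 M), 110 °C, 1–2 h, acetone swept out with N2; concentrate, use crude together with the excess 9
Reagents that add atoms: none
Why: A thermal retro-hetero-Diels–Alder loss of acetone gives acylketene 10, which the open 4-OH of 9 captures (the 2-OH is hydrogen-bonded to the ester carbonyl), a known entry to aryl β-keto esters that makes the hindered depside C–O bond before ring A and its two ortho substituents exist.

Step 4
Reactants: 11 methyl 2-hydroxy-6-methyl-4-[(3,5,7-trioxooctanoyl)oxy]benzoate
Product: 13 methyl lecanorate (methyl 4-[(2,4-dihydroxy-6-methylbenzoyl)oxy]-2-hydroxy-6-methylbenzoate), via cyclic aldol adduct 12 (not isolated)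
Conditions: Et3N (2 equiv), CH2Cl2, −20 → 0 °C; then HCl (4 M in 1,4-dioxane), 0 °C → rt
Reagents that add atoms: none
Why: Et3N reversibly enolizes 11, the chain carbon C2 between the aryl ester and the C3 ketone adds to the C7 methyl ketone to give 12, and loss of water followed by enolization of the C3 and C5 carbonyls delivers the benzene ring, the acid stage dehydrating any 12 that remains. The closest known reaction type is the biomimetic intramolecular aldol condensation–aromatization of 3,5,7-triketo esters obtained by dioxinone thermolysis and acylketene capture, which copies the orsellinic acid fold. Ring A, the only ring formed, closes in a 6-exo-trig mode with respect to the C7 carbonyl through the new C1–C6 bond (chain C2–C7). No stereocentre results, because the two sp3 centres of 12 are transient and are erased on aromatization. The C2-to-C7 aldol has to beat attack of the C5 enol oxygen on C1 (4-hydroxy-2-pyrone), Claisen attack of the C6 methylene on C1 (2,4,6-trihydroxyacetophenone), E1cB return to ketene 10 (all three expel the aryloxide) and the aldol of C8 onto C3. The substrate favours the aldol since it alone among the C1-centred paths breaks no C–O bond and C7 is the least hindered carbonyl, while a weak amine base at or below 0 °C in a non-nucleophilic solvent supplies no alkoxide, the carried-over 9 can recapture any ketene, and aromatization makes the aldol path irreversible.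

Step 5
Reactants: 13 methyl lecanorate
Product: 14 methyl evernate (methyl 2-hydroxy-4-[(2-hydroxy-4-methoxy-6-methylbenzoyl)oxy]-6-methylbenzoate)
Conditions: MeI (1.1 equiv), K2CO3 (1.1 equiv), acetone, rt
Reagents that add atoms: iodomethane (MeI), CI
Why: A Williamson-type O-methylation under weak base should touch only the ring A 4-OH, the most acidic and the only phenol not hydrogen-bonded, while the two ortho-hydroxy ester phenols stay chelated and the depside ester tolerates carbonate in acetone at room temperature.

Step 6
Reactants: 14 methyl evernate
Product: 15 methyl 4-[(3-chloro-2-hydroxy-4-methoxy-6-methylbenzoyl)oxy]-2-hydroxy-6-methylbenzoate (target)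
Conditions: SO2Cl2 (1.0 equiv, slow addition), 2,2,6,6-tetramethylpiperidine (10 mol %), PhMe, 0 °C → rt, dark
Reagents that add atoms: sulfuryl chloride, O=S(=O)(Cl)Cl
Why: In this amine-catalysed ortho-selective electrophilic chlorination of phenols, the hindered amine is turned into its N-chloro derivative, which hydrogen-bonds to the phenolic OH and hands chlorine to the adjacent carbon, so in ring A (richer than ring B, which carries an acyloxy group where ring A carries OMe) C3, ortho to both 2-OH and 4-OMe, should be taken in preference to C5, the para site that uncatalysed SO2Cl2 tends to attack.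

## Compound list

1 | 2,2,6-trimethyl-4H-1,3-dioxin-4-one | CC1=CC(=O)OC(C)(C)O1 | starting material
2 | acetyl chloride | CC(=O)Cl | starting material
3 | lithium 2,2-dimethyl-6-methylidene-6H-1,3-dioxin-4-olate (lithium dienolate of 1) | [Li+].[O-]C1=CC(=C)OC(C)(C)O1 | intermediate
4 | 2,2-dimethyl-6-(2-oxopropyl)-4H-1,3-dioxin-4-one (keto-dioxinone) | CC(=O)CC1=CC(=O)OC(C)(C)O1 | intermediate
5 | N-methoxy-N-methylacetamide | CC(=O)N(C)OC | starting material
6 | dilithium dianion of 4 (ring dienolate plus terminal enolate) | [Li+].[Li+].C=C([O-])C=C1C=C([O-])OC(C)(C)O1 | intermediate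
7 | dilithium tetrahedral adduct of 6 and 5 (racemic carbinolamine alkoxide, ring dienolate retained) | [Li+].[Li+].CON(C)C(C)([O-])CC(=O)C=C1C=C([O-])OC(C)(C)O1 | intermediate
8 | 6-(2,4-dioxopentyl)-2,2-dimethyl-4H-1,3-dioxin-4-one (diketo-dioxinone) | CC(=O)CC(=O)CC1=CC(=O)OC(C)(C)O1 | intermediate
9 | methyl orsellinate (methyl 2,4-dihydroxy-6-methylbenzoate) | COC(=O)c1c(C)cc(O)cc1O | starting material
10 | 3,5,7-trioxooct-1-en-1-one (acylketene) | CC(=O)CC(=O)CC(=O)C=C=O | intermediate
11 | methyl 2-hydroxy-6-methyl-4-[(3,5,7-trioxooctanoyl)oxy]benzoate | COC(=O)c1c(C)cc(OC(=O)CC(=O)CC(=O)CC(C)=O)cc1O | intermediate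
12 | methyl 2-hydroxy-4-[(2-hydroxy-2-methyl-4,6-dioxocyclohexane-1-carbonyl)oxy]-6-methylbenzoate (transient mixture of stereoisomers) | COC(=O)c1c(C)cc(OC(=O)C2C(=O)CC(=O)CC2(C)O)cc1O | intermediate
13 | methyl lecanorate | COC(=O)c1c(C)cc(OC(=O)c2c(C)cc(O)cc2O)cc1O | intermediate
14 | methyl evernate | COC(=O)c1c(C)cc(OC(=O)c2c(C)cc(OC)cc2O)cc1O | intermediate
15 | methyl 4-[(3-chloro-2-hydroxy-4-methoxy-6-methylbenzoyl)oxy]-2-hydroxy-6-methylbenzoate | COC(=O)c1c(C)cc(OC(=O)c2c(C)cc(OC)c(Cl)c2O)cc1O | target

## Step count and risks

Total step count: 6. Longest linear sequence: 6 steps (1 → 4 → 8 → 11 → 13 → 14 → 15).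

**Step 4 (most likely to fail).**
- Risk: expulsion of the aryloxide may outrun the aldol closure, because the departing phenoxide is stabilised by its para ester. The routes for this are lactonization through the C5 enol oxygen, Claisen closure from C6, or E1cB reversal to the ketene.
- Fallback: it sets out from 9 and comes back at 14, and joins a finished ring A acid to ring B by classical depside esterification.
- One portion of 9 would be O-methylated at its unchelated 4-OH (MeI, K2CO3, acetone, rt) to methyl everninate F1.
- Saponification (KOH, aqueous DMSO, heat; cold HCl) would give everninic acid F2.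
- F2 would then be condensed with a second portion of 9 using trifluoroacetic anhydride in toluene at rt. This acylates the free 4-OH of 9 and should give 14 directly.

**Step 6.**
- Risk: poor site selectivity. Chlorination may occur para to the 2-OH at C5, twice on ring A, or on ring B, because the directing OH is already held in an intramolecular hydrogen bond.
- Fallback: it sets out from 9 and comes back at 15. Chlorine is placed on a symmetric arene where only one outcome is possible.
- Commercial 3,5-dimethoxytoluene F3 would be lithiated between its two methoxy groups (n-BuLi, THF, 0 °C → rt, directed ortho metalation) to 2,6-dimethoxy-4-methylphenyllithium F4.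
- Quenching with C2Cl6 would give 2-chloro-1,3-dimethoxy-5-methylbenzene F5.
- The two free ring positions of F5 are equivalent, so Rieche formylation (Cl2CHOMe, TiCl4, CH2Cl2) can give only 3-chloro-2,4-dimethoxy-6-methylbenzaldehyde F6.
- BCl3 (CH2Cl2, −78 → 0 °C) would cleave, by chelation, the methoxy group ortho to the formyl group and give 3-chloro-2-hydroxy-4-methoxy-6-methylbenzaldehyde F7.
- Pinnick oxidation (NaClO2, sulfamic acid, aqueous dioxane) would give 3-chloro-2-hydroxy-4-methoxy-6-methylbenzoic acid F8.
- Condensation of F8 with 9 (trifluoroacetic anhydride, toluene, rt) should give 15.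

**Step 3.**
- Risk: capture of the ketene by a weakly nucleophilic phenol may be too slow, and at 110 °C the aryl β-keto ester can revert to the ketene. Intramolecular O-capture by the C5 enol or ketene dimerization would then drain the material.
- Fallback: it sets out from 8 and comes back at 14. Ring A is closed while the dioxinone is still in place.
- Et3N in CH2Cl2 at rt would drive the same aldol aromatization, with dioxinone C5 as the nucleophile, to 7-hydroxy-2,2,5-trimethyl-4H-1,3-benzodioxin-4-one F9.
- MeI and K2CO3 in acetone would give 7-methoxy-2,2,5-trimethyl-4H-1,3-benzodioxin-4-one F10.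
- Irradiation at 300 nm in CH2Cl2 at rt in the presence of 9 would expel acetone and give 3-methoxy-5-methyl-6-(oxomethylidene)cyclohexa-2,4-dien-1-one F11. This ortho-quinoketene has no internal enol to trap it, so the 4-OH of 9 takes it up (photochemical depside formation) to give 14.

## Further compounds

F1 | step 4 | methyl everninate (methyl 2-hydroxy-4-methoxy-6-methylbenzoate) | COC(=O)c1c(C)cc(OC)cc1O
F2 | step 4 | everninic acid (2-hydroxy-4-methoxy-6-methylbenzoic acid) | OC(=O)c1c(C)cc(OC)cc1O
F3 | step 6 | 3,5-dimethoxytoluene (purchased) | COc1cc(C)cc(OC)c1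
F4 | step 6 | 2,6-dimethoxy-4-methylphenyllithium | [Li]c1c(OC)cc(C)cc1OC
F5 | step 6 | 2-chloro-1,3-dimethoxy-5-methylbenzene | COc1cc(C)cc(OC)c1Cl
F6 | step 6 | 3-chloro-2,4-dimethoxy-6-methylbenzaldehyde | COc1cc(C)c(C=O)c(OC)c1Cl
F7 | step 6 | 3-chloro-2-hydroxy-4-methoxy-6-methylbenzaldehyde | COc1cc(C)c(C=O)c(O)c1Cl
F8 | step 6 | 3-chloro-2-hydroxy-4-methoxy-6-methylbenzoic acid | COc1cc(C)c(C(=O)O)c(O)c1Cl
F9 | step 3 | 7-hydroxy-2,2,5-trimethyl-4H-1,3-benzodioxin-4-one | CC1(C)OC(=O)c2c(C)cc(O)cc2O1
F10 | step 3 | 7-methoxy-2,2,5-trimethyl-4H-1,3-benzodioxin-4-one | CC1(C)OC(=O)c2c(C)cc(OC)cc2O1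
F11 | step 3 | 3-methoxy-5-methyl-6-(oxomethylidene)cyclohexa-2,4-dien-1-one | O=C=C1C(=O)C=C(OC)C=C1C
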